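The data come from a simulation for an exercise, noise included.

Start at the closed vessel: E and J go in, nothing leaves, and the readings show how far E got.

| flask | E | J | remark | time |
|---|---|---|---|---|
| Saturday's | 0.33 M | 1.8 equiv | run made earlier |  |
| epsilon | 0.49 M | 1.80 equiv |  | 8.0 d |
| theta | 0.49 M | 2.70 equiv |  | 8.0 d |

Saturday's run (percent of the E charged)

| time / d | E / % | Q / % |
|---|---|---|
| 0.333 | 75.8 | 22.0 |
| 0.833 | 60.3 | 38.1 |
| 1.67 | 46.4 | 51.1 |
| 2.50 | 34.7 | 56.9 |
| 4.00 | 27.0 | 61.9 |
| 5.00 | 25.3 | 62.5 |

(readings scatter by 1 percentage point)



- part of the E that has reacted at the end, epsilon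
- part of the E that has reacted at the end, theta
- what raising the equivalents of J from its lowest to its highest value here does to the part of the E that has reacted (changes below 5 percentage points count as none) (it rises / no change / it falls)

In Saturday's run E flattens near 25.3% by 5.00 d. Suppose J, the limiting reagent, has run out there. Now divide the rate at which [J] falls by the rate at which [E] falls: time drops out. Assume that this ratio carries over to the new flasks; that assumption is the weak link. Reckon that ratio over the whole run, as the J charged over the E reacted:

1.8 equiv / 74.7% = 2.41

Call this the price, the J spent for each E reacted. Divide each new charge by it: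

epsilon: 1.80 equiv / 2.41 = 74.7% of the E

theta: 2.70 equiv / 2.41 = 112% of the E, which is more than was charged

Now test the weak link. E and Q together end 12.2% short of the charge, and that loss appears after Q forms. Take it as one J per E lost from Q, and take it out of the price:

(1.8 equiv − 12.2%) / 74.7% = 2.25

At this trimmed price, my reckoning puts epsilon at 80.0%. Commit to 74.7% to 80.0% for epsilon and 100% for theta.

The forecast gives 80% for epsilon and 90% for theta, lower than this reckoning for theta: “More J raises conversion under both readings”.

The flasks give 81.2% for epsilon and 97.8% for theta, and the answer on the trend is that it rises.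

    E + J → G + Q (k = 0.0735 L mol⁻¹ h⁻¹)
    J ⇌ L (K = 0.270, k = 0.0550 h⁻¹)
    J + G ⇌ Z, settled at all times (K = 1360 L mol⁻¹)
    J + Q → X (k = 0.0153 L mol⁻¹ h⁻¹)

Epsilon ran E + J to G + Q first, with 77% of its turnover behind it at 1.60 d, against 44% for J + Q to X, while G went on to Z, 0.383 M at 8.00 d beside 0.0151 M of free G. By then free J stood at 2.11% of its charge, and the J gone per E reacted came to 2.17 against the price of 2.41. A neighbour of epsilon charged with 1.10 equiv of J reads 45.6% at that price; it gave 54.8% at 8.00 d, with 1.1% of its J free.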